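Ring B (labdane numbering) carries the retron of an alkyne Diels–Alder reaction: its tetrasubstituted C8=C9 alkene is flanked by C7 and by the quaternary C10, and the C6 oxygen sits 1,4 to C9. Ring B is therefore disconnected to a ring A 2-ethoxy-1,3-diene (C7=C6(OEt)–C5=C10, C10 already bearing C20) and but-2-ynal (C8≡C9, formyl carbon C11). One intermolecular [4+2] cycloaddition closes ring B, creates the quaternary C10 under control of the C3/C4 stereocentres of ring A, leaves C6 as a masked ketone and delivers C11 as an aldehyde for side-chain growth. Ring A comes from a desymmetrising CBS reduction of a 2,2-disubstituted cyclohexane-1,3-dione.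

Key step: step 8

Remark: labdane numbering is used for all skeletal carbons (C17 on C8, C18 = 4α-methyl, C19 = 4β-CH2O, C20 on C10; β = the face of ring A that carries C19); the CBS reduction is assumed to follow the usual preference of 2-alkyl-2-methylcyclohexane-1,3-diones for a hydroxyl cis to the larger C2 substituent, so C3 is first made 3β and is inverted through the ketone in steps 13 and 14.

Step 1
Reactants: 1 2-methylcyclohexane-1,3-dione; 2 formaldehyde
Product: 3 2-(hydroxymethyl)-2-methylcyclohexane-1,3-dione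
Conditions: 37% aq. HCHO, H2O, 20 °C
Reagents that add atoms: none
Why: Aldol addition (Tollens-type hydroxymethylation) of the acidic 2-methyl-1,3-dione to formaldehyde should stop at the quaternary mono-adduct, because the new carbon (future C4) has no hydrogen left for elimination or further reaction.

Step 2
Reactants: 3 2-(hydroxymethyl)-2-methylcyclohexane-1,3-dione; 4 3-methylbutanoyl chloride
Product: 5 (1-methyl-2,6-dioxocyclohexyl)methyl 3-methylbutanoate
Conditions: pyridine, DMAP (cat.), CH2Cl2, 0 to 20 °C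
Reagents that add atoms: none
Why: DMAP-catalysed esterification (nucleophilic acyl substitution) installs the C19 isovalerate of the target at the outset and at the same time blocks retro-aldol loss of formaldehyde.

Step 3
Reactants: 5 (1-methyl-2,6-dioxocyclohexyl)methyl 3-methylbutanoate
Product: 6 [(1S,2S)-2-hydroxy-1-methyl-6-oxocyclohexyl]methyl 3-methylbutanoate
Conditions: (R)-2-methyl-CBS-oxazaborolidine (20 mol%), BH3·SMe2 (0.6 equiv), THF, −30 °C; MeOH quench
Reagents that add atoms: none
Why: Corey–Bakshi–Shibata reduction desymmetrises the prochiral dione, since the (R)-catalyst is expected to give the (S)-carbinol and, of the two enantiotopic carbonyl groups, the one that can be attacked anti to the larger acyloxymethyl group should react, which fixes C4 as S and places the new hydroxyl cis to C19 (3β).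

Step 4
Reactants: 6 [(1S,2S)-2-hydroxy-1-methyl-6-oxocyclohexyl]methyl 3-methylbutanoate
Product: 7 [(1S,6S)-1-methyl-2-oxo-6-(triethylsilyloxy)cyclohexyl]methyl 3-methylbutanoate
Conditions: Et3SiCl, imidazole, DMF, 0 to 20 °C
Reagents that add atoms: chlorotriethylsilane CC[Si](Cl)(CC)CC
Why: Silyl ether formation protects the β-hydroxy ketone against retro-aldol cleavage and O-sulfonylation in the enolate steps, with a group that the acid of step 12 removes together with the enol ether.

Step 5
Reactants: 7 [(1S,6S)-1-methyl-2-oxo-6-(triethylsilyloxy)cyclohexyl]methyl 3-methylbutanoate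
Product: 9 [(1S,6S)-1,3-dimethyl-2-oxo-6-(triethylsilyloxy)cyclohexyl]methyl 3-methylbutanoate (both epimers at the new methyl-bearing carbon), via lithium enolate 8 (not isolated)
Conditions: LDA (LiN(i-Pr)2, 1.05 equiv), THF, −78 °C; MeI, −78 to −30 °C
Reagents that add atoms: iodomethane CI
Why: Kinetic enolate alkylation, in which LDA deprotonates the only enolisable ketone α-carbon (C10, more acidic than the ester α-carbon) and methyl iodide introduces the future C20, whose configuration is irrelevant because this carbon becomes sp2 in step 6.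

Step 6
Reactants: 9 [(1S,6S)-1,3-dimethyl-2-oxo-6-(triethylsilyloxy)cyclohexyl]methyl 3-methylbutanoate
Product: 11 [(1S,6S)-1,3-dimethyl-6-(triethylsilyloxy)-2-(trifluoromethylsulfonyloxy)cyclohex-2-en-1-yl]methyl 3-methylbutanoate, via potassium enolate 10 (not isolated)
Conditions: KHMDS (KN(SiMe3)2, 1.0 equiv), THF, −78 °C; PhNTf2, −78 to 0 °C
Reagents that add atoms: N-phenylbis(trifluoromethanesulfonimide) O=S(=O)(N(c1ccccc1)S(=O)(=O)C(F)(F)F)C(F)(F)F
Why: Enol triflate formation, in which the ketone can enolise only towards C10 because C4 is quaternary, so O-sulfonylation of the potassium enolate should give the tetrasubstituted C5=C10 enol triflate as a single regioisomer.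

Step 7
Reactants: 11 [(1S,6S)-1,3-dimethyl-6-(triethylsilyloxy)-2-(trifluoromethylsulfonyloxy)cyclohex-2-en-1-yl]methyl 3-methylbutanoate; 12 tributyl(1-ethoxyvinyl)stannane
Product: 13 [(1S,6S)-2-(1-ethoxyethenyl)-1,3-dimethyl-6-(triethylsilyloxy)cyclohex-2-en-1-yl]methyl 3-methylbutanoate
Conditions: Pd(PPh3)4 (5 mol%), LiCl (3 equiv), CuI (10 mol%), THF, 65 °C
Reagents that add atoms: none
Why: Stille cross-coupling of the vinyl triflate with the α-ethoxyvinylstannane, assisted by LiCl and CuI at this hindered position as for 2,6,6-trimethylcyclohexenyl triflates, should give the 2-ethoxy-1,3-diene directly and under neutral conditions.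

Step 8
Reactants: 13 [(1S,6S)-2-(1-ethoxyethenyl)-1,3-dimethyl-6-(triethylsilyloxy)cyclohex-2-en-1-yl]methyl 3-methylbutanoate; 14 but-2-ynal
Product: 15 6-ethoxy-19-(3-methylbutanoyloxy)-3β-(triethylsilyloxy)-12,13,14,15,16-pentanorlabda-5,8-dien-11-al (10β-methyl)
Conditions: 14 (3 equiv), BHT (cat.), toluene, 90 °C, sealed tube
Reagents that add atoms: none
Why: Normal-electron-demand Diels–Alder reaction in which the electron-rich diene C7=C6(OEt)–C5=C10 and the ynal C8≡C9 combine in a concerted but asynchronous [4+2] cycloaddition, the C7–C8 bond (enol-ether terminus to the β-carbon of the ynal) leading and the C9–C10 bond following, to give the cyclohexa-1,4-diene directly. The closest known reaction type is the cycloaddition of 1-vinyl-2,6,6-trimethylcyclohexene-type semicyclic dienes with acetylenic dienophiles, used to build drimane and labdane decalins with an angular methyl group, together with cycloadditions of 2-alkoxy and 2-silyloxy dienes with ynals and ynoates. Ring B is the only ring closed, by intermolecular [4+2] cycloaddition across C7 and C10 (six-membered, suprafacial on the diene). The one new stereocentre, C10, is controlled by C4 and C3: ring A should react in the half-chair that holds the larger C19 acyloxymethyl group pseudoaxial on the β-face and the 3β-silyloxy group pseudoequatorial, so the alkyne adds to the α-face to avoid a 1,3-diaxial clash with C19, and C20 ends up β, cis to C19. The step needs "para" regioselectivity (formyl-bearing C9 to C10, methyl-bearing C8 to C7), which the 2-ethoxy donor secures by making C7 the nucleophilic terminus, and it needs the alkyne and not the carbonyl group of the ynal to react, which the absence of a Lewis acid favours.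

Step 9
Reactants: 15 6-ethoxy-19-(3-methylbutanoyloxy)-3β-(triethylsilyloxy)-12,13,14,15,16-pentanorlabda-5,8-dien-11-al; 16 1-(triphenylphosphoranylidene)propan-2-one
Product: 17 (11E)-6-ethoxy-19-(3-methylbutanoyloxy)-3β-(triethylsilyloxy)-14,15-dinorlabda-5,8,11-trien-13-one
Conditions: toluene, 100 °C
Reagents that add atoms: none
Why: Wittig olefination with the stabilised acetonylidene ylide should convert the hindered, β-cyclocitral-like aldehyde into the (E)-enone under neutral conditions that spare the enol ether, the silyl ether and the ester.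

Step 10
Reactants: 17 (11E)-6-ethoxy-19-(3-methylbutanoyloxy)-3β-(triethylsilyloxy)-14,15-dinorlabda-5,8,11-trien-13-one
Product: 18 6-ethoxy-19-(3-methylbutanoyloxy)-3β-(triethylsilyloxy)-14,15-dinorlabda-5,8-dien-13-one
Conditions: [(Ph3P)CuH]6 (0.4 equiv), H2O (5 equiv), benzene, 20 °C
Reagents that add atoms: none
Why: Copper hydride conjugate reduction (Stryker's reagent) delivers hydride to C11, the unhindered β-carbon of the enone, and should leave the tetrasubstituted C8=C9 alkene and the enol ether untouched, as in the reduction of β-ionone to dihydro-β-ionone.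

Step 11
Reactants: 18 6-ethoxy-19-(3-methylbutanoyloxy)-3β-(triethylsilyloxy)-14,15-dinorlabda-5,8-dien-13-one; 19 allyl diethylphosphonoacetate
Product: 20 allyl (13E)-6-ethoxy-19-(3-methylbutanoyloxy)-3β-(triethylsilyloxy)labda-5,8,13-trien-15-oate
Conditions: NaH, THF, 0 to 45 °C
Reagents that add atoms: none
Why: Horner–Wadsworth–Emmons olefination of the methyl ketone builds the C13=C14 enoate with the (E)-isomer favoured (ester anti to the larger C12 chain), the minor (Z)-isomer to be removed by chromatography.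

Step 12
Reactants: 20 allyl (13E)-6-ethoxy-19-(3-methylbutanoyloxy)-3β-(triethylsilyloxy)labda-5,8,13-trien-15-oate
Product: 21 allyl (13E)-3β-hydroxy-19-(3-methylbutanoyloxy)-6-oxo-5α-labda-8,13-dien-15-oate
Conditions: 1 M aq. HCl, THF, 0 to 20 °C
Reagents that add atoms: water O
Why: Acid-catalysed enol ether hydrolysis (with cleavage of the triethylsilyl ether) unveils the C6 ketone, and C5 should be protonated from the α-face, opposite the two β-axial groups C19 and C20, which gives the trans ring fusion (5α-H) that is also the thermodynamically preferred one.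

Step 13
Reactants: 21 allyl (13E)-3β-hydroxy-19-(3-methylbutanoyloxy)-6-oxo-5α-labda-8,13-dien-15-oate
Product: 22 allyl (13E)-19-(3-methylbutanoyloxy)-3,6-dioxo-5α-labda-8,13-dien-15-oate
Conditions: Dess–Martin periodinane, NaHCO3, CH2Cl2, 0 to 20 °C
Reagents that add atoms: none
Why: Dess–Martin oxidation converts the equatorial 3β-alcohol into the ketone under buffered, non-enolising conditions that should leave the β,γ-unsaturated C6 ketone unconjugated.

Step 14
Reactants: 22 allyl (13E)-19-(3-methylbutanoyloxy)-3,6-dioxo-5α-labda-8,13-dien-15-oate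
Product: 23 allyl (13E)-3α,6β-dihydroxy-19-(3-methylbutanoyloxy)-5α-labda-8,13-dien-15-oate
Conditions: L-Selectride (LiBH(s-Bu)3, 3 equiv), THF, −78 °C; H2O
Reagents that add atoms: none
Why: Diastereoselective ketone reduction with a bulky trialkylborohydride, in which equatorial attack at C3 should give the axial 3α-alcohol (as for 4,4-disubstituted 3-oxo terpenoids) and attack at C6 from the α-face, opposite C19 and C20, should give the axial 6β-alcohol, while the esters survive at −78 °C.

Step 15
Reactants: 23 allyl (13E)-3α,6β-dihydroxy-19-(3-methylbutanoyloxy)-5α-labda-8,13-dien-15-oate; 4 3-methylbutanoyl chloride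
Product: 24 allyl (13E)-6β-hydroxy-3α,19-bis(3-methylbutanoyloxy)-5α-labda-8,13-dien-15-oate
Conditions: 4 (1.5 equiv), pyridine, DMAP (cat.), CH2Cl2, 0 to 20 °C
Reagents that add atoms: none
Why: Chemoselective DMAP-catalysed esterification, in which the 3α-hydroxyl should react while the 6β-hydroxyl, 1,3-diaxial to both C19 and C20, is too hindered to be acylated under these conditions.

Step 16
Reactants: 24 allyl (13E)-6β-hydroxy-3α,19-bis(3-methylbutanoyloxy)-5α-labda-8,13-dien-15-oate
Product: 25 (13E)-6β-hydroxy-3α,19-bis(3-methylbutanoyloxy)-5α-labda-8,13-dien-15-oic acid (3R,4S,5R,6R,10S; CNP0333611.1)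
Conditions: Pd(PPh3)4 (5 mol%), morpholine, THF, 20 °C
Reagents that add atoms: none
Why: Tsuji–Trost deallylation, in which zerovalent palladium ionises the allyl ester and morpholine traps the allyl fragment, should free the C15 acid without touching the two isovalerates, the C6 alcohol or the alkenes.

Compound list
1 | 2-methylcyclohexane-1,3-dione | CC1C(=O)CCCC1=O | starting material
2 | formaldehyde | C=O | starting material
3 | 2-(hydroxymethyl)-2-methylcyclohexane-1,3-dione | CC1(CO)C(=O)CCCC1=O | intermediate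
4 | 3-methylbutanoyl chloride (isovaleryl chloride) | CC(C)CC(=O)Cl | starting material
5 | (1-methyl-2,6-dioxocyclohexyl)methyl 3-methylbutanoate | CC(C)CC(=O)OCC1(C)C(=O)CCCC1=O | intermediate
6 | [(1S,2S)-2-hydroxy-1-methyl-6-oxocyclohexyl]methyl 3-methylbutanoate (hydroxyl cis to the acyloxymethyl group) | O=C1CCC[C@H](O)[C@]1(C)COC(=O)CC(C)C | intermediate
7 | [(1S,6S)-1-methyl-2-oxo-6-(triethylsilyloxy)cyclohexyl]methyl 3-methylbutanoate | O=C1CCC[C@H](O[Si](CC)(CC)CC)[C@]1(C)COC(=O)CC(C)C | intermediate
8 | lithium enolate of 7 (C5–O, C5=C10) | [Li+].[O-]C1=CCC[C@H](O[Si](CC)(CC)CC)[C@]1(C)COC(=O)CC(C)C | intermediate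
9 | [(1S,6S)-1,3-dimethyl-2-oxo-6-(triethylsilyloxy)cyclohexyl]methyl 3-methylbutanoate (both epimers at the new methyl-bearing carbon) | O=C1C(C)CC[C@H](O[Si](CC)(CC)CC)[C@]1(C)COC(=O)CC(C)C | intermediate
10 | potassium enolate of 9 (tetrasubstituted, C5=C10) | [K+].[O-]C1=C(C)CC[C@H](O[Si](CC)(CC)CC)[C@]1(C)COC(=O)CC(C)C | intermediate
11 | [(1S,6S)-1,3-dimethyl-6-(triethylsilyloxy)-2-(trifluoromethylsulfonyloxy)cyclohex-2-en-1-yl]methyl 3-methylbutanoate | FC(F)(F)S(=O)(=O)OC1=C(C)CC[C@H](O[Si](CC)(CC)CC)[C@]1(C)COC(=O)CC(C)C | intermediate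
12 | tributyl(1-ethoxyvinyl)stannane | CCCC[Sn](CCCC)(CCCC)C(=C)OCC | starting material
13 | [(1S,6S)-2-(1-ethoxyethenyl)-1,3-dimethyl-6-(triethylsilyloxy)cyclohex-2-en-1-yl]methyl 3-methylbutanoate | C=C(OCC)C1=C(C)CC[C@H](O[Si](CC)(CC)CC)[C@]1(C)COC(=O)CC(C)C | intermediate
14 | but-2-ynal | CC#CC=O | starting material
15 | 6-ethoxy-19-(3-methylbutanoyloxy)-3β-(triethylsilyloxy)-12,13,14,15,16-pentanorlabda-5,8-dien-11-al (10β-methyl, 4α-methyl) | CC1=C(C=O)[C@@]2(C)CC[C@H](O[Si](CC)(CC)CC)[C@](C)(COC(=O)CC(C)C)C2=C(OCC)C1 | intermediate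
16 | 1-(triphenylphosphoranylidene)propan-2-one | CC(=O)C=P(c1ccccc1)(c1ccccc1)c1ccccc1 | starting material
17 | (11E)-6-ethoxy-19-(3-methylbutanoyloxy)-3β-(triethylsilyloxy)-14,15-dinorlabda-5,8,11-trien-13-one | CC1=C(/C=C/C(C)=O)[C@@]2(C)CC[C@H](O[Si](CC)(CC)CC)[C@](C)(COC(=O)CC(C)C)C2=C(OCC)C1 | intermediate
18 | 6-ethoxy-19-(3-methylbutanoyloxy)-3β-(triethylsilyloxy)-14,15-dinorlabda-5,8-dien-13-one | CC1=C(CCC(C)=O)[C@@]2(C)CC[C@H](O[Si](CC)(CC)CC)[C@](C)(COC(=O)CC(C)C)C2=C(OCC)C1 | intermediate
19 | allyl diethylphosphonoacetate | CCOP(=O)(OCC)CC(=O)OCC=C | starting material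
20 | allyl (13E)-6-ethoxy-19-(3-methylbutanoyloxy)-3β-(triethylsilyloxy)labda-5,8,13-trien-15-oate | CC1=C(CC/C(C)=C/C(=O)OCC=C)[C@@]2(C)CC[C@H](O[Si](CC)(CC)CC)[C@](C)(COC(=O)CC(C)C)C2=C(OCC)C1 | intermediate
21 | allyl (13E)-3β-hydroxy-19-(3-methylbutanoyloxy)-6-oxo-5α-labda-8,13-dien-15-oate | CC1=C(CC/C(C)=C/C(=O)OCC=C)[C@@]2(C)CC[C@H](O)[C@](C)(COC(=O)CC(C)C)[C@@H]2C(=O)C1 | intermediate
22 | allyl (13E)-19-(3-methylbutanoyloxy)-3,6-dioxo-5α-labda-8,13-dien-15-oate | CC1=C(CC/C(C)=C/C(=O)OCC=C)[C@@]2(C)CCC(=O)[C@](C)(COC(=O)CC(C)C)[C@@H]2C(=O)C1 | intermediate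
23 | allyl (13E)-3α,6β-dihydroxy-19-(3-methylbutanoyloxy)-5α-labda-8,13-dien-15-oate | CC1=C(CC/C(C)=C/C(=O)OCC=C)[C@@]2(C)CC[C@@H](O)[C@](C)(COC(=O)CC(C)C)[C@@H]2[C@H](O)C1 | intermediate
24 | allyl (13E)-6β-hydroxy-3α,19-bis(3-methylbutanoyloxy)-5α-labda-8,13-dien-15-oate | CC1=C(CC/C(C)=C/C(=O)OCC=C)[C@@]2(C)CC[C@@H](OC(=O)CC(C)C)[C@](C)(COC(=O)CC(C)C)[C@@H]2[C@H](O)C1 | intermediate
25 | (13E)-6β-hydroxy-3α,19-bis(3-methylbutanoyloxy)-5α-labda-8,13-dien-15-oic acid, (3R,4S,5R,6R,10S), CNP0333611.1 | CC1=C(CC/C(C)=C/C(=O)O)[C@@]2(C)CC[C@@H](OC(=O)CC(C)C)[C@](C)(COC(=O)CC(C)C)[C@@H]2[C@H](O)C1 | target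

Total step count: 16
Longest linear sequence: 16 steps (1 to 25)

Steps most likely to fail

Step 8. The diene is twisted out of planarity by the quaternary C4 and by the inside methyl group on C10, so cycloaddition may be slower than thermal polymerisation of the ynal, and discrimination between the two faces of C10 may be incomplete. The fallback sets out from 13 and comes back to the route at 15; it takes the aldehyde oxidation level out of the cycloaddition. But-2-ynoic acid is converted (EtSH, DCC, DMAP, CH2Cl2) into S-ethyl but-2-ynethioate F1, a thermally robust dienophile that can be forced onto 13 at about 12 kbar in CH2Cl2 at 25 to 40 °C to give, with the same regiochemistry, the thioester cycloadduct F2. Fukuyama reduction of F2 (Et3SiH, Pd/C, acetone, 20 °C) then gives aldehyde 15 without touching the ester, the silyl ether or the enol ether.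

Step 14. The basic borohydride may deprotonate the hindered β,γ-unsaturated C6 ketone in place of reducing it, with migration of the C8=C9 double bond into conjugation, and equatorial attack at C3 may be incomplete next to the axial acyloxymethyl group. The fallback sets out from 21 and comes back at 23; it handles the two carbonyl groups one after the other. Luche reduction of 21 (NaBH4, CeCl3·7H2O, MeOH, −40 °C), which is non-basic, reduces the C6 ketone from the α-face and gives the 3β,6β-diol F3. Dess–Martin periodinane (1 equiv, CH2Cl2, 0 °C) then oxidises the accessible equatorial 3β-hydroxyl, but not the 1,3-diaxially screened 6β-hydroxyl, to the 3-oxo-6β-ol F4. Reduction of this single ketone with LiBH(s-Bu)3 (THF, −78 °C) gives 23.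

Step 11. Olefination of a methyl ketone gives incomplete control of the C13=C14 geometry, and loss of material to the (Z)-isomer may be serious. The fallback sets out from 15 and comes back at 20; it builds the trisubstituted alkene stereospecifically. Reduction of 15 (NaBH4, MeOH, 0 °C) gives the allylic alcohol F5, and Appel bromination (CBr4, PPh3, 2,6-lutidine, CH2Cl2, −20 °C) gives the allylic bromide F6. Alkylation of the dianion of allyl 3-oxobutanoate (NaH, then n-BuLi, THF, 0 °C) at its terminal carbon gives the β-keto ester F7. Enolisation and phosphorylation (NaH, ClP(O)(OEt)2, Et2O, 0 °C) give the (Z)-enol phosphate F8, and Me2CuLi (Et2O, −78 to −50 °C) replaces the phosphate by methyl with retention to give the (E)-enoate 20.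

Further compounds
F1 | step 8 | S-ethyl but-2-ynethioate | CC#CC(=O)SCC
F2 | step 8 | S-ethyl 6-ethoxy-19-(3-methylbutanoyloxy)-3β-(triethylsilyloxy)-12,13,14,15,16-pentanorlabda-5,8-dien-11-thioate | CC1=C(C(=O)SCC)[C@@]2(C)CC[C@H](O[Si](CC)(CC)CC)[C@](C)(COC(=O)CC(C)C)C2=C(OCC)C1
F3 | step 14 | allyl (13E)-3β,6β-dihydroxy-19-(3-methylbutanoyloxy)-5α-labda-8,13-dien-15-oate | CC1=C(CC/C(C)=C/C(=O)OCC=C)[C@@]2(C)CC[C@H](O)[C@](C)(COC(=O)CC(C)C)[C@@H]2[C@H](O)C1
F4 | step 14 | allyl (13E)-6β-hydroxy-19-(3-methylbutanoyloxy)-3-oxo-5α-labda-8,13-dien-15-oate | CC1=C(CC/C(C)=C/C(=O)OCC=C)[C@@]2(C)CCC(=O)[C@](C)(COC(=O)CC(C)C)[C@@H]2[C@H](O)C1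
F5 | step 11 | 6-ethoxy-11-hydroxy-19-(3-methylbutanoyloxy)-3β-(triethylsilyloxy)-12,13,14,15,16-pentanorlabda-5,8-diene | CC1=C(CO)[C@@]2(C)CC[C@H](O[Si](CC)(CC)CC)[C@](C)(COC(=O)CC(C)C)C2=C(OCC)C1
F6 | step 11 | 11-bromo-6-ethoxy-19-(3-methylbutanoyloxy)-3β-(triethylsilyloxy)-12,13,14,15,16-pentanorlabda-5,8-diene | CC1=C(CBr)[C@@]2(C)CC[C@H](O[Si](CC)(CC)CC)[C@](C)(COC(=O)CC(C)C)C2=C(OCC)C1
F7 | step 11 | allyl 6-ethoxy-19-(3-methylbutanoyloxy)-13-oxo-3β-(triethylsilyloxy)-16-norlabda-5,8-dien-15-oate | CC1=C(CCC(=O)CC(=O)OCC=C)[C@@]2(C)CC[C@H](O[Si](CC)(CC)CC)[C@](C)(COC(=O)CC(C)C)C2=C(OCC)C1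
F8 | step 11 | allyl (13Z)-13-(diethoxyphosphoryloxy)-6-ethoxy-19-(3-methylbutanoyloxy)-3β-(triethylsilyloxy)-16-norlabda-5,8,13-trien-15-oate | CC1=C(CC/C(OP(=O)(OCC)OCC)=C/C(=O)OCC=C)[C@@]2(C)CC[C@H](O[Si](CC)(CC)CC)[C@](C)(COC(=O)CC(C)C)C2=C(OCC)C1
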